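Numbering: C1 and C10 are the ring-fusion carbons; C2–C9 complete the ten-membered ring (CO2Me on C3, CO2H on C7, OH on C8); C11–C14 complete ring A (C11 bears the exocyclic CH2, C14 the isopropylidene carbon C15).
Enabling feature: with ring A opened at C11–C12 and C11 written as a carboxyl, C11(=O)–C10–C1–C14=C15 is a γ,δ-unsaturated acid, so the fusion bond C1–C10 is a Claisen bond; tying the C11 carboxyl to C15 through oxygen gives a 14-membered lactone (C11, O, C15, C14, C1–C10) whose ketene acetal contracts to the ten-membered ring.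
Retrosynthetic cuts, in order: C11=CH2; C11–C12 (ring A); C1–C10 with C15–O re-formed (ring contraction read backwards); C2=C3 (ring-closing olefination); C7–CO2R and C7–C8 (vinyl iodide, alkyne, ynone); the C11–O ester (succinic anhydride); C14=C1 and the two C15 methyls (alkylidene lactone).
Forward order: a chain is built on a tertiary allylic succinate; the 14-membered lactone closes first (C2=C3), the ten-membered carbocycle arises from it by ring contraction, ring A closes last (C11–C12), then methylenation and deprotection.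
Stereochemistry: C8 (R) from asymmetric transfer hydrogenation of an ynone; C1 and C10 (both S, trans fusion) from the Claisen step (E-C14=C1, boron enolate geometry, chiral diazaborolidine on boron); alkene geometries from a Wittig reaction (C14=C1), syn-hydrostannation (C6=C7) and the ring-closing olefination (C2=C3).

Key step: step 14

Abbreviations: TBS = tert-butyldimethylsilyl; PMB = 4-methoxybenzyl; TMSE = 2-(trimethylsilyl)ethyl; R* = (3E)-3-[2-(TBSO)ethyl]-5-(PMBO)-2-methylpent-3-en-2-yl (the tertiary allylic group of 6); L*BBr = (4S,5S)-2-bromo-1,3-bis{[3,5-bis(trifluoromethyl)phenyl]sulfonyl}-4,5-diphenyl-1,3,2-diazaborolidine. Compounds 13 and 15–22 are mixtures of C3 epimers; C3 becomes sp2 in step 13.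
Assumption: the (S,S)-antipode L*BBr is written on the assumption that, together with the C8 centre, it directs attack to the enolate face giving (1S,10S); this sense of induction cannot be derived from the substrate, and the reagent exists in both antipodes.

Step 1
Reactants: 1 3-(triphenyl-λ5-phosphanylidene)oxolan-2-one; 2 2-[(4-methoxybenzyl)oxy]acetaldehyde
Product: 3 (3E)-3-{2-[(4-methoxybenzyl)oxy]ethylidene}oxolan-2-one
Conditions: CH2Cl2, rt
Reagents that add atoms: none
Why: Wittig olefination with a lactone-stabilised ylide should give the (E)-α-alkylidene lactone (C2 cis to C13, anti to the C15 carbonyl), which fixes the C14=C1 geometry needed in step 14.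

Step 2
Reactants: 3 (3E)-3-{2-[(4-methoxybenzyl)oxy]ethylidene}oxolan-2-one
Product: 5 (3E)-3-(2-hydroxyethyl)-5-[(4-methoxybenzyl)oxy]-2-methylpent-3-en-2-ol, via keto alkoxide 4 (not isolated)
Conditions: MeLi (3 equiv), THF, −78 → 0 °C; then H2O
Reagents that add atoms: methyllithium, [Li]C
Why: Double 1,2-addition of an organolithium to the lactone carbonyl (through the ring-opened enone) turns C15 into the gem-dimethyl carbinol and frees the C12 hydroxyl without touching the alkene geometry.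

Step 3
Reactants: 5 (3E)-3-(2-hydroxyethyl)-5-[(4-methoxybenzyl)oxy]-2-methylpent-3-en-2-ol
Product: 6 (3E)-3-[2-(tert-butyldimethylsilyloxy)ethyl]-5-[(4-methoxybenzyl)oxy]-2-methylpent-3-en-2-ol
Conditions: TBSCl, imidazole, CH2Cl2, 0 °C
Reagents that add atoms: tert-butyldimethylsilyl chloride, CC(C)(C)[Si](C)(C)Cl
Why: Chemoselective silylation, the primary C12 hydroxyl reacting far faster than the tertiary allylic one.

Step 4
Reactants: 6 (3E)-3-[2-(tert-butyldimethylsilyloxy)ethyl]-5-[(4-methoxybenzyl)oxy]-2-methylpent-3-en-2-ol; 7 succinic anhydride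
Product: 9 hydrogen succinate R*O2C-CH2CH2-CO2H, via lithium alkoxide 8 (not isolated)
Conditions: n-BuLi (1.0 equiv), THF, −78 °C; then 7, −78 °C → rt; cold dilute HCl to pH 4
Reagents that add atoms: none
Why: O-Acylation of a preformed tertiary lithium alkoxide by ring-opening of a cyclic anhydride is a reliable way to esterify a hindered tertiary allylic alcohol and brings in C8–C11 in one operation.

Step 5
Reactants: 10 trimethyl phosphonoacetate; 11 4-bromobut-1-yne
Product: 13 methyl 2-(dimethoxyphosphoryl)hex-5-ynoate (racemic), via sodium enolate 12 (not isolated)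
Conditions: NaH (1.0 equiv), DMF, 0 °C; then 11, rt → 50 °C
Reagents that add atoms: none
Why: C-Alkylation of a phosphonoacetate anion with a primary bromide; the new centre (C3) is racemic, which does not matter because it becomes sp2 in step 13.

Step 6
Reactants: 9 hydrogen succinate R*O2C-CH2CH2-CO2H; 13 methyl 2-(dimethoxyphosphoryl)hex-5-ynoate
Product: 15 ynone R*O2C-CH2CH2-C(=O)-C≡C-CH2CH2-CH(CO2Me)P(O)(OMe)2, via acid chloride 14 (not isolated)
Conditions: 1-chloro-N,N,2-trimethylprop-1-en-1-amine, CH2Cl2, 0 °C; then 13, PdCl2(PPh3)2 (cat.), CuI (cat.), Et3N, THF, rt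
Reagents that add atoms: none
Why: Neutral acid chloride formation followed by acyl Sonogashira coupling with the terminal alkyne forms the C7–C8 bond as an ynone, triethylamine being too weak a base to engage the phosphonoacetate C–H.

Step 7
Reactants: 15 ynone R*O2C-CH2CH2-C(=O)-C≡C-CH2CH2-CH(CO2Me)P(O)(OMe)2
Product: 16 (8R)-propargylic alcohol R*O2C-CH2CH2-CH(OH)-C≡C-CH2CH2-CH(CO2Me)P(O)(OMe)2
Conditions: RuCl[(R,R)-TsDPEN](p-cymene) (cat.), i-PrOH, rt
Reagents that add atoms: none
Why: Noyori asymmetric transfer hydrogenation of an ynone, in which the alkynyl group takes the place of the aryl group of aryl ketones, so the (R,R)-ligand is expected to deliver hydride to the face that gives the (R)-carbinol at C8.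

Step 8
Reactants: 16 (8R)-propargylic alcohol R*O2C-CH2CH2-CH(OH)-C≡C-CH2CH2-CH(CO2Me)P(O)(OMe)2
Product: 18 (8R)-vinyl iodide R*O2C-CH2CH2-CH(OH)-C(I)=CH-CH2CH2-CH(CO2Me)P(O)(OMe)2 (6E: I trans to C5), via vinylstannane 17 (not isolated)
Conditions: Bu3SnH, Mo(CO)3(CNtBu)3 (cat.), hydroquinone (cat.), THF, 55 °C; then I2, CH2Cl2, 0 °C
Reagents that add atoms: iodine, II
Why: Molybdenum-catalysed syn-hydrostannation of a propargylic alcohol places tin on the alkyne carbon next to the carbinol (C7) and hydrogen on C6, and iododestannylation with retention then gives the vinyl iodide with C5 cis to C8.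

Step 9
Reactants: 18 (8R)-vinyl iodide R*O2C-CH2CH2-CH(OH)-C(I)=CH-CH2CH2-CH(CO2Me)P(O)(OMe)2
Product: 19 TBS ether R*O2C-CH2CH2-CH(OTBS)-C(I)=CH-CH2CH2-CH(CO2Me)P(O)(OMe)2 (8R; 6E)
Conditions: TBSOTf, 2,6-lutidine, CH2Cl2, −78 °C
Reagents that add atoms: tert-butyldimethylsilyl triflate, CC(C)(C)[Si](C)(C)OS(=O)(=O)C(F)(F)F
Why: Silylation of a hindered secondary allylic alcohol with a silyl triflate protects O8, so that no γ-lactone can form with C11 later.

Step 10
Reactants: 19 TBS ether R*O2C-CH2CH2-CH(OTBS)-C(I)=CH-CH2CH2-CH(CO2Me)P(O)(OMe)2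
Product: 20 TMSE enoate R*O2C-CH2CH2-CH(OTBS)-C(CO2TMSE)=CH-CH2CH2-CH(CO2Me)P(O)(OMe)2 (8R; 6E)
Conditions: CO (1 atm), Me3SiCH2CH2OH, PdCl2(PPh3)2 (cat.), Et3N, DMF, 50 °C
Reagents that add atoms: carbon monoxide, [C-]#[O+]; 2-(trimethylsilyl)ethanol, C[Si](C)(C)CCO
Why: Palladium-catalysed alkoxycarbonylation of a vinyl iodide goes with retention and gives the (E)-enoate (C5 trans to the ester), oxidative addition of zerovalent palladium to C–I being much faster than ionisation of the hindered tertiary allylic ester.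

Step 11
Reactants: 20 TMSE enoate R*O2C-CH2CH2-CH(OTBS)-C(CO2TMSE)=CH-CH2CH2-CH(CO2Me)P(O)(OMe)2
Product: 21 allylic alcohol HOCH2-CH=C[(CH2)2OTBS]-CMe2-O2C-CH2CH2-CH(OTBS)-C(CO2TMSE)=CH-CH2CH2-CH(CO2Me)P(O)(OMe)2 (8R; C14=C1 E; 6E)
Conditions: DDQ, CH2Cl2/pH 7 phosphate buffer, 0 °C
Reagents that add atoms: none
Why: Oxidative cleavage of a PMB ether by DDQ (hydride abstraction from the electron-rich benzylic position, then hydrolysis) leaves silyl ethers, esters and the phosphonate untouched.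

Step 12
Reactants: 21 allylic alcohol HOCH2-CH=C[(CH2)2OTBS]-CMe2-O2C-CH2CH2-CH(OTBS)-C(CO2TMSE)=CH-CH2CH2-CH(CO2Me)P(O)(OMe)2
Product: 22 enal OHC-CH=C[(CH2)2OTBS]-CMe2-O2C-CH2CH2-CH(OTBS)-C(CO2TMSE)=CH-CH2CH2-CH(CO2Me)P(O)(OMe)2 (8R; C14=C1 E; 6E)
Conditions: Dess–Martin periodinane, CH2Cl2, 0 °C → rt
Reagents that add atoms: none
Why: Dess–Martin oxidation of a primary allylic alcohol gives the (E)-enal under near-neutral conditions without alkene isomerisation.

Step 13
Reactants: 22 enal OHC-CH=C[(CH2)2OTBS]-CMe2-O2C-CH2CH2-CH(OTBS)-C(CO2TMSE)=CH-CH2CH2-CH(CO2Me)P(O)(OMe)2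
Product: 23 14-membered lactone (ring C11(=O)-O-C15Me2-C14[(CH2)2OTBS]=C1H-C2H=C3(CO2Me)-C4H2-C5H2-C6H=C7(CO2TMSE)-C8H(OTBS)-C9H2-C10H2; 8R; all three C=C E)
Conditions: LiCl, DBU, MeCN, rt, slow addition to 1 mM
Reagents that add atoms: none
Why: Intramolecular Horner–Wadsworth–Emmons olefination under Masamune–Roush conditions at high dilution closes the 14-membered ring, and an α-substituted phosphonoacetate with an enal should give the (E)-trisubstituted dienoate (C1 trans to CO2Me) from both C3 epimers.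

Step 14
Reactants: 23 14-membered lactone
Product: 26 (1S,8R,10S)-acid (ten-membered ring C1–C10 with C2=C3(CO2Me) and C6=C7(CO2TMSE) both E; OTBS on C8; CO2H on C10; C[=C(CH3)2]CH2CH2OTBS on C1), via boron ketene acetal 24 (not isolated), via acyloxyborane 25 (not isolated)
Conditions: L*BBr (2.5 equiv), i-Pr2NEt, CH2Cl2, −78 °C; then → rt, 48 h; aqueous work-up
Reagents that add atoms: none
Why: Coordination of boron to the lactone carbonyl and deprotonation of C10 by the hindered amine (soft enolisation) give boron ketene acetal 24 with C9 cis to the O–B oxygen, which on warming undergoes a suprafacial [3,3]-sigmatropic shift through the six-atom array C10=C11–O–C15–C14=C1, forming C1–C10 and breaking C15–O; the closest known reaction type is the Ireland–Claisen ring contraction of macrolactones through chiral boron enolates. The ten-membered ring closes by transannular ring contraction (14 to 10 members), the eight-atom tether C2–C9 bridging two pseudo-equatorial positions of a chair transition state, not by an end-to-end cyclisation. C1 and C10 are created together: the (E)-C14=C1 geometry from step 1 and the enolate geometry are translated by the chair into the trans C1/C10 relationship, and the (S,S)-diazaborolidine on boron, acting with the C8 centre, selects the enolate face that leads to (1S,10S). The step needs site-selective enolisation, which the substrate secures because only the lactone has α-hydrogens (C3 and C7 are sp2 and flanked by branched positions), and it needs the tertiary allylic C15–O bond to survive the Lewis acid, which the electron-poor dienoate on C14=C1 ensures by disfavouring an allyl cation. Cleavage of C15–O can only leave the tetrasubstituted isopropylidene, and the freed C11 carboxyl sits where ring A is closed in step 18.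

Step 15
Reactants: 26 (1S,8R,10S)-acid
Product: 27 S-ethyl thioester of 26 (C11(=O)SEt)
Conditions: EtSH, DCC, DMAP (cat.), CH2Cl2, 0 °C → rt
Reagents that add atoms: ethanethiol, CCS
Why: Steglich-type thioesterification activates C11 as an acyl donor that is inert to the next two steps.

Step 16
Reactants: 27 S-ethyl thioester of 26
Product: 28 primary alcohol (C12–OH; C8–OTBS, TMSE ester and thioester retained)
Conditions: HF·pyridine, pyridine, THF, 0 °C
Reagents that add atoms: none
Why: Selective desilylation, a primary TBS ether being cleaved by buffered HF·pyridine much faster than the hindered secondary one, while the TMSE ester is stable to these conditions.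

Step 17
Reactants: 28 primary alcohol (C12–OH)
Product: 29 primary iodide (C12–I)
Conditions: I2, PPh3, imidazole, CH2Cl2, 0 °C
Reagents that add atoms: iodine, II
Why: Appel-type iodination of a primary alcohol by SN2 displacement of the alkoxyphosphonium ion, to which the thioester and the alkenes are inert.

Step 18
Reactants: 29 primary iodide (C12–I)
Product: 31 trans-fused ring-A ketone (C11=O; 1S,8R,10S), via alkylzinc iodide 30 (not isolated)
Conditions: activated Zn dust, DMA, 40 °C; then PdCl2(PPh3)2 (cat.), toluene, rt; aq. NH4Cl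
Reagents that add atoms: none
Why: Zinc insertion into the primary C–I bond followed by intramolecular Fukuyama coupling (palladium-catalysed acylation of the alkylzinc by the thioester) forms C11–C12 and closes ring A as a six-membered ketone under non-basic conditions, so C10 and the trans fusion are kept.

Step 19
Reactants: 31 trans-fused ring-A ketone
Product: 32 C11-methylene compound (TBS ether and TMSE ester of the target)
Conditions: Zn, CH2Br2, TiCl4, THF/CH2Cl2, 0 °C → rt
Reagents that add atoms: dibromomethane, BrCBr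
Why: Takai–Lombardo methylenation with a non-basic gem-dimetallic reagent converts hindered, enolisable ketones without epimerisation at C10 and leaves the esters alone.

Step 20
Reactants: 32 C11-methylene compound
Product: 33 microeunicellol A
Conditions: TBAF, THF, 0 °C → rt; then pH 4 phosphate buffer
Reagents that add atoms: none
Why: Fluoride-induced fragmentation of the 2-(trimethylsilyl)ethyl ester (loss of ethene) and Si–O cleavage of the TBS ether occur in one operation, while the methyl ester is untouched.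

Compound list
1 | 3-(triphenyl-λ5-phosphanylidene)oxolan-2-one | O=C1OCCC1=P(c1ccccc1)(c1ccccc1)c1ccccc1 | starting material
2 | 2-[(4-methoxybenzyl)oxy]acetaldehyde | O=CCOCc1ccc(OC)cc1 | starting material
3 | (3E)-3-{2-[(4-methoxybenzyl)oxy]ethylidene}oxolan-2-one | COc1ccc(COC/C=C2\CCOC2=O)cc1 | intermediate
4 | lithium (3E)-3-acetyl-5-[(4-methoxybenzyl)oxy]pent-3-en-1-olate (keto alkoxide, not isolated) | [Li+].[O-]CC/C(=C\COCc1ccc(OC)cc1)C(C)=O | intermediate
5 | (3E)-3-(2-hydroxyethyl)-5-[(4-methoxybenzyl)oxy]-2-methylpent-3-en-2-ol | COc1ccc(COC/C=C(\CCO)C(C)(C)O)cc1 | intermediate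
6 | (3E)-3-[2-(tert-butyldimethylsilyloxy)ethyl]-5-[(4-methoxybenzyl)oxy]-2-methylpent-3-en-2-ol | COc1ccc(COC/C=C(\CCO[Si](C)(C)C(C)(C)C)C(C)(C)O)cc1 | intermediate
7 | succinic anhydride | O=C1CCC(=O)O1 | starting material
8 | lithium alkoxide of 6 (not isolated) | [Li+].[O-]C(C)(C)/C(CCO[Si](C)(C)C(C)(C)C)=C/COCc1ccc(OC)cc1 | intermediate
9 | hydrogen succinate of 6, R*O2C-CH2CH2-CO2H (carries C8–C11) | COc1ccc(COC/C=C(\CCO[Si](C)(C)C(C)(C)C)C(C)(C)OC(=O)CCC(=O)O)cc1 | intermediate
10 | trimethyl phosphonoacetate | COC(=O)CP(=O)(OC)OC | starting material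
11 | 4-bromobut-1-yne | C#CCCBr | starting material
12 | sodium enolate of 10 (not isolated) | [Na+].COC(=O)[CH-]P(=O)(OC)OC | intermediate
13 | methyl 2-(dimethoxyphosphoryl)hex-5-ynoate (racemic) | C#CCCC(C(=O)OC)P(=O)(OC)OC | intermediate
14 | acid chloride of 9, R*O2C-CH2CH2-COCl (not isolated) | COc1ccc(COC/C=C(\CCO[Si](C)(C)C(C)(C)C)C(C)(C)OC(=O)CCC(=O)Cl)cc1 | intermediate
15 | ynone R*O2C-CH2CH2-C(=O)-C≡C-CH2CH2-CH(CO2Me)P(O)(OMe)2 | COc1ccc(COC/C=C(\CCO[Si](C)(C)C(C)(C)C)C(C)(C)OC(=O)CCC(=O)C#CCCC(C(=O)OC)P(=O)(OC)OC)cc1 | intermediate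
16 | (8R)-propargylic alcohol | COc1ccc(COC/C=C(\CCO[Si](C)(C)C(C)(C)C)C(C)(C)OC(=O)CC[C@@H](O)C#CCCC(C(=O)OC)P(=O)(OC)OC)cc1 | intermediate
17 | (8R)-vinylstannane, Bu3Sn on C7, Sn and H cis (not isolated) | COc1ccc(COC/C=C(\CCO[Si](C)(C)C(C)(C)C)C(C)(C)OC(=O)CC[C@@H](O)/C(=C\CCC(C(=O)OC)P(=O)(OC)OC)[Sn](CCCC)(CCCC)CCCC)cc1 | intermediate
18 | (8R,6E)-vinyl iodide, I on C7 | COc1ccc(COC/C=C(\CCO[Si](C)(C)C(C)(C)C)C(C)(C)OC(=O)CC[C@@H](O)/C(I)=C\CCC(C(=O)OC)P(=O)(OC)OC)cc1 | intermediate
19 | TBS ether of 18 | COc1ccc(COC/C=C(\CCO[Si](C)(C)C(C)(C)C)C(C)(C)OC(=O)CC[C@@H](O[Si](C)(C)C(C)(C)C)/C(I)=C\CCC(C(=O)OC)P(=O)(OC)OC)cc1 | intermediate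
20 | (8R,6E)-TMSE enoate, CO2TMSE on C7 | COc1ccc(COC/C=C(\CCO[Si](C)(C)C(C)(C)C)C(C)(C)OC(=O)CC[C@@H](O[Si](C)(C)C(C)(C)C)/C(C(=O)OCC[Si](C)(C)C)=C\CCC(C(=O)OC)P(=O)(OC)OC)cc1 | intermediate
21 | primary allylic alcohol (20 with PMBO replaced by OH) | OC/C=C(\CCO[Si](C)(C)C(C)(C)C)C(C)(C)OC(=O)CC[C@@H](O[Si](C)(C)C(C)(C)C)/C(C(=O)OCC[Si](C)(C)C)=C\CCC(C(=O)OC)P(=O)(OC)OC | intermediate
22 | (E)-enal (21 with CH2OH oxidised to CHO) | O=C/C=C(\CCO[Si](C)(C)C(C)(C)C)C(C)(C)OC(=O)CC[C@@H](O[Si](C)(C)C(C)(C)C)/C(C(=O)OCC[Si](C)(C)C)=C\CCC(C(=O)OC)P(=O)(OC)OC | intermediate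
23 | 14-membered lactone: C11 carbonyl, ring O on C15 (gem-dimethyl), C14 bearing CH2CH2OTBS, (E)-C14=C1, (E)-C2=C3 with CO2Me, (E)-C6=C7 with CO2TMSE, (8R)-OTBS | O=C1OC(C)(C)/C(CCO[Si](C)(C)C(C)(C)C)=C/C=C(/C(=O)OC)CC/C=C(/C(=O)OCC[Si](C)(C)C)[C@H](O[Si](C)(C)C(C)(C)C)CC1 | intermediate
24 | boron ketene acetal of 23 (C10=C11, C9 cis to O–B; not isolated) | O1C(C)(C)/C(CCO[Si](C)(C)C(C)(C)C)=C/C=C(/C(=O)OC)CC/C=C(/C(=O)OCC[Si](C)(C)C)[C@H](O[Si](C)(C)C(C)(C)C)C/C=C1\OB2N(S(=O)(=O)c3cc(cc(c3)C(F)(F)F)C(F)(F)F)[C@@H](c3ccccc3)[C@H](c3ccccc3)N2S(=O)(=O)c4cc(cc(c4)C(F)(F)F)C(F)(F)F | intermediate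
25 | acyloxyborane of 26 (not isolated) | CC(C)(C)[Si](C)(C)OCCC(=C(C)C)[C@H]1/C=C(/C(=O)OC)CC/C=C(/C(=O)OCC[Si](C)(C)C)[C@H](O[Si](C)(C)C(C)(C)C)C[C@@H]1C(=O)OB2N(S(=O)(=O)c3cc(cc(c3)C(F)(F)F)C(F)(F)F)[C@@H](c3ccccc3)[C@H](c3ccccc3)N2S(=O)(=O)c4cc(cc(c4)C(F)(F)F)C(F)(F)F | intermediate
26 | (1S,8R,10S)-acid: ten-membered ring, CO2H (C11) on C10, C[=C(CH3)2]CH2CH2OTBS on C1, trans | CC(C)(C)[Si](C)(C)OCCC(=C(C)C)[C@H]1/C=C(/C(=O)OC)CC/C=C(/C(=O)OCC[Si](C)(C)C)[C@H](O[Si](C)(C)C(C)(C)C)C[C@@H]1C(=O)O | intermediate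
27 | S-ethyl thioester of 26 | CC(C)(C)[Si](C)(C)OCCC(=C(C)C)[C@H]1/C=C(/C(=O)OC)CC/C=C(/C(=O)OCC[Si](C)(C)C)[C@H](O[Si](C)(C)C(C)(C)C)C[C@@H]1C(=O)SCC | intermediate
28 | primary alcohol (C12–OH) | OCCC(=C(C)C)[C@H]1/C=C(/C(=O)OC)CC/C=C(/C(=O)OCC[Si](C)(C)C)[C@H](O[Si](C)(C)C(C)(C)C)C[C@@H]1C(=O)SCC | intermediate
29 | primary iodide (C12–I) | ICCC(=C(C)C)[C@H]1/C=C(/C(=O)OC)CC/C=C(/C(=O)OCC[Si](C)(C)C)[C@H](O[Si](C)(C)C(C)(C)C)C[C@@H]1C(=O)SCC | intermediate
30 | alkylzinc iodide (C12–ZnI; not isolated) | I[Zn]CCC(=C(C)C)[C@H]1/C=C(/C(=O)OC)CC/C=C(/C(=O)OCC[Si](C)(C)C)[C@H](O[Si](C)(C)C(C)(C)C)C[C@@H]1C(=O)SCC | intermediate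
31 | trans-fused ring-A ketone (C11=O) | O=C1CCC(=C(C)C)[C@H]2/C=C(/C(=O)OC)CC/C=C(/C(=O)OCC[Si](C)(C)C)[C@H](O[Si](C)(C)C(C)(C)C)C[C@H]12 | intermediate
32 | C11-methylene compound (O8-TBS, C7-TMSE ester of the target) | C=C1CCC(=C(C)C)[C@H]2/C=C(/C(=O)OC)CC/C=C(/C(=O)OCC[Si](C)(C)C)[C@H](O[Si](C)(C)C(C)(C)C)C[C@H]12 | intermediate
33 | microeunicellol A | C=C1CCC(=C(C)C)[C@H]2/C=C(/C(=O)OC)CC/C=C(/C(=O)O)[C@H](O)C[C@H]12 | target

Total step count: 20. Longest linear sequence: 19 steps (steps 1–4 and 6–20, from 1 and 2 to 33); step 5 is a one-step branch.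

Steps most likely to fail

Step 14. The hindered tertiary ester may be enolised only slowly by the bulky borane. The rearrangement may also leak through a boat or through the other enolate geometry, which gives the C10 epimer, and face selection is poor if the reagent and the C8 centre are mismatched. The fallback sets out from 23 and drops reagent control. LiHMDS with Me3SiCl/Et3N in THF/DMPU at −78 °C gives the trimethylsilyl ketene acetal F1, which rearranges on warming to 60 °C (classical silyl Ireland–Claisen ring contraction, the face chosen by the C8-substituted macrocycle alone). The trimethylsilyl ester F2 is hydrolysed on work-up. Where this gives the C10-epimeric acid F3, the conditions of step 15 turn it into the C10-epimeric thioester F4, and DBU in toluene equilibrates F4 α to the thioester carbonyl towards the trans-disposed isomer; the C1–H, which is doubly allylic and γ to the C3 ester, may be deprotonated competitively under these conditions. The fallback comes back to the route at 27.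

Step 18. Zinc insertion may be slow, with protodezincation of the organozinc competing, and acyl transfer to palladium may be sluggish at the α-branched thioester. The fallback sets out from 28 and replaces acylation by carbonyl addition and oxidation. Fukuyama reduction (Et3SiH, Pd/C, acetone) gives the hydroxy aldehyde F5, and I2/PPh3/imidazole gives the iodo aldehyde F6. Intramolecular alkylchromium addition (CrCl2, catalytic cobalt phthalocyanine Co(C32H16N8), DMF) then closes ring A as the ring-A carbinol F7, a mixture of C11 epimers. Dess–Martin oxidation returns to 31.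

Step 6. The acid chloride may collapse by attack of the neighbouring ester carbonyl with loss of the tertiary allylic group (succinic anhydride formation), or the phosphonoacetate may add to the ynone. The fallback sets out from 9 and avoids any acyl chloride. DCC, EtSH and catalytic DMAP give the S-ethyl thioester F8, which is coupled with alkyne 13 by palladium/copper-mediated thioester alkynylation (PdCl2(dppf), tri(2-furyl)phosphine, CuI, Et3N, DMF, 50 °C). The fallback comes back to the route at 15.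

Further compounds
F1 | step 14 | trimethylsilyl ketene acetal of 23 (C9 cis to OSi) | O1C(C)(C)/C(CCO[Si](C)(C)C(C)(C)C)=C/C=C(/C(=O)OC)CC/C=C(/C(=O)OCC[Si](C)(C)C)[C@H](O[Si](C)(C)C(C)(C)C)C/C=C1\O[Si](C)(C)C
F2 | step 14 | trimethylsilyl ester of the C10-epimeric acid | CC(C)(C)[Si](C)(C)OCCC(=C(C)C)[C@H]1/C=C(/C(=O)OC)CC/C=C(/C(=O)OCC[Si](C)(C)C)[C@H](O[Si](C)(C)C(C)(C)C)C[C@H]1C(=O)O[Si](C)(C)C
F3 | step 14 | C10-epimeric acid (C10 epimer of 26) | CC(C)(C)[Si](C)(C)OCCC(=C(C)C)[C@H]1/C=C(/C(=O)OC)CC/C=C(/C(=O)OCC[Si](C)(C)C)[C@H](O[Si](C)(C)C(C)(C)C)C[C@H]1C(=O)O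
F4 | step 14 | C10-epimeric S-ethyl thioester (C10 epimer of 27) | CC(C)(C)[Si](C)(C)OCCC(=C(C)C)[C@H]1/C=C(/C(=O)OC)CC/C=C(/C(=O)OCC[Si](C)(C)C)[C@H](O[Si](C)(C)C(C)(C)C)C[C@H]1C(=O)SCC
F5 | step 18 | hydroxy aldehyde (C11 aldehyde, C12–OH) | OCCC(=C(C)C)[C@H]1/C=C(/C(=O)OC)CC/C=C(/C(=O)OCC[Si](C)(C)C)[C@H](O[Si](C)(C)C(C)(C)C)C[C@@H]1C=O
F6 | step 18 | iodo aldehyde (C11 aldehyde, C12–I) | ICCC(=C(C)C)[C@H]1/C=C(/C(=O)OC)CC/C=C(/C(=O)OCC[Si](C)(C)C)[C@H](O[Si](C)(C)C(C)(C)C)C[C@@H]1C=O
F7 | step 18 | ring-A carbinol (C11–OH, both epimers) | OC1CCC(=C(C)C)[C@H]2/C=C(/C(=O)OC)CC/C=C(/C(=O)OCC[Si](C)(C)C)[C@H](O[Si](C)(C)C(C)(C)C)C[C@H]12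
F8 | step 6 | S-ethyl thioester of 9 | COc1ccc(COC/C=C(\CCO[Si](C)(C)C(C)(C)C)C(C)(C)OC(=O)CCC(=O)SCC)cc1
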